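**Retrosynthetic overview**

1. Labels: cyclopentane C1 (fusion C–O), C2 (CMe2), C3 (CH–O), C4, C5 (fusion CH); seven-membered ring C5, C6 (C=O), C7 (quaternary: Me, side chain), C8 (CHMe), C9, C10, C1. The strategy rests on the C6 ketone flanked by quaternary C7, which is bonded to the C8 methine: with a C9=C10 alkene this is the γ,δ-unsaturated ketone left by a Claisen shift whose ether oxygen bridged C6 and C10.
2. Target ⇐ furan-to-butenolide oxidation, C5 epimerisation to the trans fusion and C9=C10 reduction of cyclohept-4-enone 23 ⇐ [3,3] ring expansion of the cis-fused alkylidene propenyl tetrahydrofuran 22 (makes C7–C8 and the seven-membered ring).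
3. 22 ⇐ (E)-iodo enol ether 18 + furylethylborane (B-alkyl Suzuki coupling); 18 ⇐ anti iodoetherification of a C5 propynyl group by the C10 hydroxyl.
4. C10 by transfer hydrogenation of an epoxy ynone; C1 and C5 by Sharpless epoxidation and anti opening with a propynylalane; the cyclopentene from (R)-3-hydroxy-2,2-dimethylcyclopentanone (C3).
5. Ring order: cyclopentane (from the dione) → tetrahydrofuran → seven-membered carbocycle → butenolide.

Key step: step 17

Remark: 1-propynyllithium (commercial) is taken as the propyne building block, and the (R) sense of step 1 is assumed from the usual oxazaborolidine model with the gem-dimethyl carbon as the large group; the antipodal catalyst would be used if analysis of 2 showed the opposite sense.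

**Route**

Step 1
Reactants: 1 2,2-dimethylcyclopentane-1,3-dione
Product: 2 (R)-3-hydroxy-2,2-dimethylcyclopentan-1-one
Conditions: (S)-2-methyl-CBS-oxazaborolidine (10 mol %), BH3·SMe2 (0.6 equiv, slow addition), THF, −20 °C
Reagents that add atoms: none
Why: Corey–Bakshi–Shibata reduction of one of two homotopic carbonyl groups, the catalyst distinguishing the quaternary C2 side (large) from the ring CH2 side (small), should set C3 as (R), and sub-stoichiometric borane limits diol formation.

Step 2
Reactants: 2 (R)-3-hydroxy-2,2-dimethylcyclopentan-1-one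
Product: 3 (R)-3-(tert-butyldimethylsilyloxy)-2,2-dimethylcyclopentan-1-one
Conditions: t-BuMe2SiCl, imidazole, DMF, rt
Reagents that add atoms: tert-butyldimethylsilyl chloride, CC(C)(C)[Si](C)(C)Cl
Why: Imidazole-promoted silylation of a secondary alcohol gives an ether that should last to the final step and biases the ring faces later.

Step 3
Reactants: 3 (R)-3-(tert-butyldimethylsilyloxy)-2,2-dimethylcyclopentan-1-one
Product: 4 (R)-4-(tert-butyldimethylsilyloxy)-5,5-dimethylcyclopent-1-en-1-yl trifluoromethanesulfonate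
Conditions: KN(SiMe3)2, THF, −78 °C; PhNTf2, −78 → 0 °C
Reagents that add atoms: N-phenyl-bis(trifluoromethanesulfonimide), O=S(=O)(N(c1ccccc1)S(=O)(=O)C(F)(F)F)C(F)(F)F
Why: Enolisation is possible only toward the CH2 side because the other α-carbon is quaternary, so O-triflation of the potassium enolate should give a single enol triflate.

Step 4
Reactants: 4 (R)-4-(tert-butyldimethylsilyloxy)-5,5-dimethylcyclopent-1-en-1-yl trifluoromethanesulfonate
Product: 5 methyl (R)-4-(tert-butyldimethylsilyloxy)-5,5-dimethylcyclopent-1-ene-1-carboxylate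
Conditions: Pd(OAc)2 (5 mol %), PPh3, Et3N, CO (1 atm), MeOH/DMF, 50 °C
Reagents that add atoms: carbon monoxide, [C-]#[O+]; methanol, CO
Why: Palladium-catalysed alkoxycarbonylation of an enol triflate (oxidative addition, CO insertion, methanolysis) installs C10 at the ester level.

Step 5
Reactants: 5 methyl (R)-4-(tert-butyldimethylsilyloxy)-5,5-dimethylcyclopent-1-ene-1-carboxylate
Product: 6 (R)-[4-(tert-butyldimethylsilyloxy)-5,5-dimethylcyclopent-1-en-1-yl]methanol
Conditions: i-Bu2AlH (2.5 equiv), CH2Cl2, −78 → 0 °C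
Reagents that add atoms: none
Why: 1,2-Reduction of the enoate by the aluminium hydride gives the primary allylic alcohol needed for the epoxidation and leaves the silyl ether untouched.

Step 6
Reactants: 6 (R)-[4-(tert-butyldimethylsilyloxy)-5,5-dimethylcyclopent-1-en-1-yl]methanol
Product: 7 [(1R,3R,5R)-3-(tert-butyldimethylsilyloxy)-2,2-dimethyl-6-oxabicyclo[3.1.0]hexan-1-yl]methanol (epoxide oxygen trans to the silyloxy group)
Conditions: Ti(Oi-Pr)4, D-(−)-diisopropyl tartrate, t-BuOOH, 4 Å sieves, CH2Cl2, −20 °C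
Reagents that add atoms: tert-butyl hydroperoxide, CC(C)(C)OO
Why: Sharpless asymmetric epoxidation of a primary (E)-2,3-disubstituted allylic alcohol with the D-(−)-tartrate (the antipode that gives (2R,3R)-epoxy alcohols from simple (E)-allylic alcohols) should deliver oxygen to the C1=C5 face anti to the C3 silyloxy group, so reagent and substrate bias reinforce and C1 is set.

Step 7
Reactants: 7 [(1R,3R,5R)-3-(tert-butyldimethylsilyloxy)-2,2-dimethyl-6-oxabicyclo[3.1.0]hexan-1-yl]methanol
Product: 8 (1S,3R,5R)-3-(tert-butyldimethylsilyloxy)-2,2-dimethyl-6-oxabicyclo[3.1.0]hexane-1-carbaldehyde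
Conditions: Dess–Martin periodinane, NaHCO3, CH2Cl2, 0 °C → rt
Reagents that add atoms: none
Why: Buffered Dess–Martin oxidation gives an epoxy aldehyde that has no α-hydrogen and therefore cannot epimerise.

Step 8
Reactants: 8 (1S,3R,5R)-3-(tert-butyldimethylsilyloxy)-2,2-dimethyl-6-oxabicyclo[3.1.0]hexane-1-carbaldehyde; 9 1-propynyllithium
Product: 10 1-[(1R,3R,5R)-3-(tert-butyldimethylsilyloxy)-2,2-dimethyl-6-oxabicyclo[3.1.0]hexan-1-yl]but-2-yn-1-ol (both carbinol epimers)
Conditions: 9 (1.3 equiv), THF, −78 °C; aq. NH4Cl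
Reagents that add atoms: none
Why: Acetylide 1,2-addition to the aldehyde is much faster than epoxide opening at −78 °C, and no selectivity at C10 is needed because the carbinol is oxidised next.

Step 9
Reactants: 10 1-[(1R,3R,5R)-3-(tert-butyldimethylsilyloxy)-2,2-dimethyl-6-oxabicyclo[3.1.0]hexan-1-yl]but-2-yn-1-ol
Product: 11 1-[(1S,3R,5R)-3-(tert-butyldimethylsilyloxy)-2,2-dimethyl-6-oxabicyclo[3.1.0]hexan-1-yl]but-2-yn-1-one
Conditions: Dess–Martin periodinane, NaHCO3, CH2Cl2, 0 °C → rt
Reagents that add atoms: none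
Why: Dess–Martin oxidation of the propargylic alcohols converges both epimers to one ynone under neutral conditions that spare the epoxide.

Step 10
Reactants: 11 1-[(1S,3R,5R)-3-(tert-butyldimethylsilyloxy)-2,2-dimethyl-6-oxabicyclo[3.1.0]hexan-1-yl]but-2-yn-1-one
Product: 12 (S)-1-[(1R,3R,5R)-3-(tert-butyldimethylsilyloxy)-2,2-dimethyl-6-oxabicyclo[3.1.0]hexan-1-yl]but-2-yn-1-ol
Conditions: Ru[(R,R)-TsDPEN](p-cymene) (5 mol %), i-PrOH, rt
Reagents that add atoms: none
Why: Noyori asymmetric transfer hydrogenation of an α,β-acetylenic ketone is catalyst-controlled (alkynyl group against the fully substituted sp3 carbon) and should set C10 as (S), threo to the epoxide oxygen, a relation that hydroxyl-directed epoxidation of the corresponding allylic alcohol would not give.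

Step 11
Reactants: 12 (S)-1-[(1R,3R,5R)-3-(tert-butyldimethylsilyloxy)-2,2-dimethyl-6-oxabicyclo[3.1.0]hexan-1-yl]but-2-yn-1-ol; 9 1-propynyllithium
Product: 14 (S)-1-[(1R,3R,5R)-3-(tert-butyldimethylsilyloxy)-1-hydroxy-2,2-dimethyl-5-(prop-1-yn-1-yl)cyclopentyl]but-2-yn-1-ol, via diethyl(prop-1-yn-1-yl)aluminium 13 (not isolated)
Conditions: 9 (4 equiv), Et2AlCl (4 equiv), toluene, 0 °C; then 12, 0 °C → rt
Reagents that add atoms: none
Why: In the known distal-carbon opening of 2,3-epoxy alcohols by diethylalkynylalanes the C10 aluminium alkoxide should deliver the propynyl group to the secondary epoxide carbon C5 (not the quaternary C1) with inversion, which places the alkyne trans to the C1 hydroxyl and cis to the C10 side chain.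

Step 12
Reactants: 14 (S)-1-[(1R,3R,5R)-3-(tert-butyldimethylsilyloxy)-1-hydroxy-2,2-dimethyl-5-(prop-1-yn-1-yl)cyclopentyl]but-2-yn-1-ol
Product: 16 (S)-1-[(1R,3R,5R)-3-(tert-butyldimethylsilyloxy)-2,2-dimethyl-5-(prop-1-yn-1-yl)-1-(triethylsilyloxy)cyclopentyl]but-2-yn-1-ol, via bis(triethylsilyl) ether 15 (not isolated)
Conditions: Et3SiOTf (3 equiv), 2,6-lutidine, CH2Cl2, −78 °C → rt; then MeOH, pyridinium p-toluenesulfonate (cat.), 0 °C
Reagents that add atoms: triethylsilyl trifluoromethanesulfonate, CC[Si](CC)(CC)OS(=O)(=O)C(F)(F)F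
Why: Exhaustive silylation by the silyl triflate followed by selective methanolysis of the far less hindered secondary propargylic ether should leave only the tertiary C1 oxygen protected, which blocks its own cyclisations in steps 13–14 and a retro-aldol after the key step.

Step 13
Reactants: 16 (S)-1-[(1R,3R,5R)-3-(tert-butyldimethylsilyloxy)-2,2-dimethyl-5-(prop-1-yn-1-yl)-1-(triethylsilyloxy)cyclopentyl]but-2-yn-1-ol
Product: 17 (S,E)-1-[(1R,3R,5R)-3-(tert-butyldimethylsilyloxy)-2,2-dimethyl-5-(prop-1-yn-1-yl)-1-(triethylsilyloxy)cyclopentyl]but-2-en-1-ol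
Conditions: NaAlH2(OCH2CH2OMe)2 (3 equiv), THF, 0 °C → rt
Reagents that add atoms: none
Why: Hydroxyl-directed trans-hydroalumination of the propargylic alcohol and protonolysis give only the (E)-alkene, while the C5 alkyne has no free neighbouring hydroxyl and should stay intact.

Step 14
Reactants: 17 (S,E)-1-[(1R,3R,5R)-3-(tert-butyldimethylsilyloxy)-2,2-dimethyl-5-(prop-1-yn-1-yl)-1-(triethylsilyloxy)cyclopentyl]but-2-en-1-ol
Product: 18 cis-fused iodo enol ether: (E)-4-(1-iodoethylidene)-8,8-dimethyl-2-[(E)-prop-1-en-1-yl]-7-(tert-butyldimethylsilyloxy)-1-(triethylsilyloxy)-3-oxabicyclo[3.3.0]octane; propenyl cis to the 1-silyloxy group; iodine trans to the ring oxygen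
Conditions: N-iodosuccinimide, NaHCO3, MeCN, 0 °C, dark
Reagents that add atoms: N-iodosuccinimide, O=C1CCC(=O)N1I
Why: In this 5-exo-dig iodoetherification the C10 hydroxyl, cis to the alkyne on the cyclopentane, should attack C6 anti to the iodonium, closing the cis-fused tetrahydrofuran and putting iodine trans to the ring oxygen and methyl cis to it.

Step 15
Reactants: 19 furan-3-carbaldehyde
Product: 20 3-ethenylfuran (3-vinylfuran)
Conditions: Ph3PCH3Br, KOt-Bu, THF, 0 °C → rt; used as a THF solution
Reagents that add atoms: methyltriphenylphosphonium bromide, C[P+](c1ccccc1)(c1ccccc1)c1ccccc1.[Br-]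
Why: Wittig methylenation of the heteroaryl aldehyde gives the volatile vinylfuran, which is carried on in solution.

Step 16
Reactants: 18 cis-fused (E)-iodo enol ether; 20 3-ethenylfuran
Product: 22 cis-fused 4-[(E)-4-(furan-3-yl)butan-2-ylidene]-8,8-dimethyl-2-[(E)-prop-1-en-1-yl]-7-(tert-butyldimethylsilyloxy)-1-(triethylsilyloxy)-3-oxabicyclo[3.3.0]octane, via B-[2-(furan-3-yl)ethyl]-9-borabicyclo[3.3.1]nonane 21 (not isolated)
Conditions: 20, 9-BBN, THF, rt; then 18, PdCl2(dppf) (10 mol %), AsPh3, Cs2CO3, DMF/H2O, rt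
Reagents that add atoms: none
Why: 9-BBN should add to the terminal vinyl carbon, and the B-alkyl Suzuki–Miyaura coupling of the vinyl iodide proceeds with retention, so the furylethyl chain ends cis to C5 and the methyl cis to the ring oxygen.

Step 17
Reactants: 22 cis-fused alkylidene propenyl tetrahydrofuran
Product: 23 cis-fused cyclohept-4-enone (overview labels): 7-[2-(furan-3-yl)ethyl]-2,2,7,8-tetramethyl-3-(tert-butyldimethylsilyloxy)-1-(triethylsilyloxy)-bicyclo[5.3.0]dec-9-en-6-one; 5-H cis to 1-OSiEt3; 7-Me and 8-Me cis to each other and trans to 1-OSiEt3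
Conditions: degassed toluene, i-Pr2NEt (0.2 equiv), 2,6-di-tert-butyl-4-methylphenol (cat.), base-washed sealed tube, 180 °C
Reagents that add atoms: none
Why: A thermal concerted [3,3] sigmatropic shift of the allyl vinyl ether C7=C6–O–C10–C9=C8 forms the C7–C8 bond while the allylic C10–O bond breaks and the oxygen becomes the C6 carbonyl; the closest known reaction type is the Claisen ring expansion of 2-alkylidene-5-vinyltetrahydrofurans to cyclohept-4-enones. The seven-membered ring (C1, C5–C10) is closed not by a cyclisation but by two-carbon enlargement of the five-membered ether, whose C6–O–C10 unit is shared with the six-atom pericyclic array, so the transition state resembles the chair of an 8-oxabicyclo[3.2.1]octene. C7 is set because the new bond must enter the enol ether face that carries the propenyl group (the convex face, fixed by the (S) centre at C10) and the (E) enol ether geometry then places methyl and side chain as in the target. C8 is set because the methyl of the (E)-propenyl group lies pseudo-equatorial in that chair-like array, which makes 7-Me and 8-Me cis. The step needs chair over boat and convex over concave face: the two-carbon C1–C5 bridge admits only the chair-like array that yields the cis ring alkene C9=C10, and C10 holds the allyl unit on the convex face. It also needs the shift to outrun acid-catalysed migration of the enol ether double bond, which the amine additive and base-washed glass are there to prevent.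

Step 18
Reactants: 23 cis-fused cyclohept-4-enone
Product: 24 cis-fused saturated ketone: 23 with C9–C10 reduced
Conditions: 2-nitrobenzenesulfonylhydrazide (excess, in portions), Et3N, CH2Cl2, rt
Reagents that add atoms: none
Why: Diimide transfers two hydrogens syn to the cis-disubstituted ring alkene and should leave the furan, the ketone and both silyl ethers alone.

Step 19
Reactants: 24 cis-fused saturated ketone
Product: 25 trans-fused ketone: C5 epimer of 24 (5-H trans to 1-OSiEt3 and cis to 7-Me, 8-Me and 3-OSi)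
Conditions: K2CO3, MeOH, rt
Reagents that add atoms: none
Why: Base equilibration through the C5–C6 enolate should favour the trans-fused hydroazulenone, the arrangement found in the target, while the mild carbonate conditions are chosen to keep β-elimination of the C1 silyloxy group slow.

Step 20
Reactants: 25 trans-fused ketone
Product: 29 butenolide bis-silyl ether: 25 with the furan replaced by a 5-oxo-2,5-dihydrofuran-3-yl group, via furan endoperoxide 26 (not isolated), via hydroxybutenolide 27 (not isolated), via hydroxy acid 28 (not isolated)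
Conditions: O2, hν, tetraphenylporphyrin (cat.), i-Pr2NEt, CH2Cl2, −78 °C; then NaBH4, EtOH, −78 → 0 °C; then 1 M HCl
Reagents that add atoms: dioxygen, O=O
Why: Singlet oxygen adds [4+2] to the furan and the hindered amine removes the less hindered α-hydrogen (Kornblum–DeLaMare-type fragmentation) to give the γ-hydroxybutenolide with the alkyl group β, whose masked aldehyde is reduced by NaBH4 and lactonises on acidification, while the C6 ketone, flanked by C7 and C5, should be too hindered to react at this temperature.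

Step 21
Reactants: 29 butenolide bis-silyl ether
Product: 30 target: (overview labels) trans-fused 1,3-dihydroxy-2,2,7,8-tetramethyl-7-[2-(5-oxo-2,5-dihydrofuran-3-yl)ethyl]bicyclo[5.3.0]decan-6-one; 1-OH and side chain on one face; 5-H, 3-OH, 7-Me and 8-Me on the other
Conditions: HF (48 % aq.), MeCN, 0 °C → rt
Reagents that add atoms: none
Why: Acidic fluoride cleaves the tertiary triethylsilyl and the hindered secondary tert-butyldimethylsilyl ether without the basic conditions that would endanger the butenolide or the β-hydroxy ketone.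

**Compound list**

1 | 2,2-dimethylcyclopentane-1,3-dione | CC1(C)C(=O)CCC1=O | starting material
2 | (R)-3-hydroxy-2,2-dimethylcyclopentan-1-one | O=C1CC[C@@H](O)C1(C)C | intermediate
3 | (R)-3-(tert-butyldimethylsilyloxy)-2,2-dimethylcyclopentan-1-one | O=C1CC[C@@H](O[Si](C)(C)C(C)(C)C)C1(C)C | intermediate
4 | (R)-4-(tert-butyldimethylsilyloxy)-5,5-dimethylcyclopent-1-en-1-yl trifluoromethanesulfonate | O=S(=O)(OC1=CC[C@@H](O[Si](C)(C)C(C)(C)C)C1(C)C)C(F)(F)F | intermediate
5 | methyl (R)-4-(tert-butyldimethylsilyloxy)-5,5-dimethylcyclopent-1-ene-1-carboxylate | COC(=O)C1=CC[C@@H](O[Si](C)(C)C(C)(C)C)C1(C)C | intermediate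
6 | (R)-[4-(tert-butyldimethylsilyloxy)-5,5-dimethylcyclopent-1-en-1-yl]methanol | OCC1=CC[C@@H](O[Si](C)(C)C(C)(C)C)C1(C)C | intermediate
7 | [(1R,3R,5R)-3-(tert-butyldimethylsilyloxy)-2,2-dimethyl-6-oxabicyclo[3.1.0]hexan-1-yl]methanol | OC[C@@]12O[C@@H]1C[C@@H](O[Si](C)(C)C(C)(C)C)C2(C)C | intermediate
8 | (1S,3R,5R)-3-(tert-butyldimethylsilyloxy)-2,2-dimethyl-6-oxabicyclo[3.1.0]hexane-1-carbaldehyde | O=C[C@@]12O[C@@H]1C[C@@H](O[Si](C)(C)C(C)(C)C)C2(C)C | intermediate
9 | 1-propynyllithium | [Li]C#CC | starting material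
10 | 1-[(1R,3R,5R)-3-(tert-butyldimethylsilyloxy)-2,2-dimethyl-6-oxabicyclo[3.1.0]hexan-1-yl]but-2-yn-1-ol, both carbinol epimers | CC#CC(O)[C@@]12O[C@@H]1C[C@@H](O[Si](C)(C)C(C)(C)C)C2(C)C | intermediate
11 | 1-[(1S,3R,5R)-3-(tert-butyldimethylsilyloxy)-2,2-dimethyl-6-oxabicyclo[3.1.0]hexan-1-yl]but-2-yn-1-one | CC#CC(=O)[C@@]12O[C@@H]1C[C@@H](O[Si](C)(C)C(C)(C)C)C2(C)C | intermediate
12 | (S)-1-[(1R,3R,5R)-3-(tert-butyldimethylsilyloxy)-2,2-dimethyl-6-oxabicyclo[3.1.0]hexan-1-yl]but-2-yn-1-ol | CC#C[C@H](O)[C@@]12O[C@@H]1C[C@@H](O[Si](C)(C)C(C)(C)C)C2(C)C | intermediate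
13 | diethyl(prop-1-yn-1-yl)aluminium | CC#C[Al](CC)CC | intermediate (not isolated)
14 | (S)-1-[(1R,3R,5R)-3-(tert-butyldimethylsilyloxy)-1-hydroxy-2,2-dimethyl-5-(prop-1-yn-1-yl)cyclopentyl]but-2-yn-1-ol | CC#C[C@H](O)[C@@]1(O)[C@@H](C#CC)C[C@@H](O[Si](C)(C)C(C)(C)C)C1(C)C | intermediate
15 | bis(triethylsilyl) ether of 14 | CC#C[C@H](O[Si](CC)(CC)CC)[C@@]1(O[Si](CC)(CC)CC)[C@@H](C#CC)C[C@@H](O[Si](C)(C)C(C)(C)C)C1(C)C | intermediate (not isolated)
16 | (S)-1-[(1R,3R,5R)-3-(tert-butyldimethylsilyloxy)-2,2-dimethyl-5-(prop-1-yn-1-yl)-1-(triethylsilyloxy)cyclopentyl]but-2-yn-1-ol | CC#C[C@H](O)[C@@]1(O[Si](CC)(CC)CC)[C@@H](C#CC)C[C@@H](O[Si](C)(C)C(C)(C)C)C1(C)C | intermediate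
17 | (S,E)-1-[(1R,3R,5R)-3-(tert-butyldimethylsilyloxy)-2,2-dimethyl-5-(prop-1-yn-1-yl)-1-(triethylsilyloxy)cyclopentyl]but-2-en-1-ol | C/C=C/[C@H](O)[C@@]1(O[Si](CC)(CC)CC)[C@@H](C#CC)C[C@@H](O[Si](C)(C)C(C)(C)C)C1(C)C | intermediate
18 | cis-fused (E)-4-(1-iodoethylidene)-8,8-dimethyl-2-[(E)-prop-1-en-1-yl]-7-(tert-butyldimethylsilyloxy)-1-(triethylsilyloxy)-3-oxabicyclo[3.3.0]octane (propenyl cis to 1-OSiEt3, iodine trans to ring O) | C/C=C/[C@@H]1O/C(=C(\C)I)[C@H]2C[C@@H](O[Si](C)(C)C(C)(C)C)C(C)(C)[C@@]12O[Si](CC)(CC)CC | intermediate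
19 | furan-3-carbaldehyde | O=Cc1ccoc1 | starting material
20 | 3-ethenylfuran | C=Cc1ccoc1 | intermediate
21 | B-[2-(furan-3-yl)ethyl]-9-borabicyclo[3.3.1]nonane | B1(CCc2ccoc2)C2CCCC1CCC2 | intermediate (not isolated)
22 | cis-fused 4-[(E)-4-(furan-3-yl)butan-2-ylidene]-8,8-dimethyl-2-[(E)-prop-1-en-1-yl]-7-(tert-butyldimethylsilyloxy)-1-(triethylsilyloxy)-3-oxabicyclo[3.3.0]octane (Claisen precursor) | C/C=C/[C@@H]1O/C(=C(\C)CCc2ccoc2)[C@H]2C[C@@H](O[Si](C)(C)C(C)(C)C)C(C)(C)[C@@]12O[Si](CC)(CC)CC | intermediate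
23 | cis-fused cyclohept-4-enone (Claisen product; C9=C10 alkene, 5-H cis to 1-OSiEt3) | C[C@@H]1C=C[C@@]2(O[Si](CC)(CC)CC)[C@H](C[C@@H](O[Si](C)(C)C(C)(C)C)C2(C)C)C(=O)[C@@]1(C)CCc1ccoc1 | intermediate
24 | cis-fused saturated ketone | C[C@@H]1CC[C@@]2(O[Si](CC)(CC)CC)[C@H](C[C@@H](O[Si](C)(C)C(C)(C)C)C2(C)C)C(=O)[C@@]1(C)CCc1ccoc1 | intermediate
25 | trans-fused saturated ketone (C5 epimer of 24) | C[C@@H]1CC[C@@]2(O[Si](CC)(CC)CC)[C@@H](C[C@@H](O[Si](C)(C)C(C)(C)C)C2(C)C)C(=O)[C@@]1(C)CCc1ccoc1 | intermediate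
26 | furan endoperoxide of 25 (2,3,7-trioxabicyclo[2.2.1]hept-5-ene unit) | C[C@@H]1CC[C@@]2(O[Si](CC)(CC)CC)[C@@H](C[C@@H](O[Si](C)(C)C(C)(C)C)C2(C)C)C(=O)[C@@]1(C)CCC1=CC2OOC1O2 | intermediate (not isolated)
27 | γ-hydroxybutenolide (4-alkyl-5-hydroxyfuran-2(5H)-one, hemiacetal epimers) | C[C@@H]1CC[C@@]2(O[Si](CC)(CC)CC)[C@@H](C[C@@H](O[Si](C)(C)C(C)(C)C)C2(C)C)C(=O)[C@@]1(C)CCC1=CC(=O)OC1O | intermediate (not isolated)
28 | (Z)-3-(hydroxymethyl)alk-2-enoic acid from reduction of 27 | C[C@@H]1CC[C@@]2(O[Si](CC)(CC)CC)[C@@H](C[C@@H](O[Si](C)(C)C(C)(C)C)C2(C)C)C(=O)[C@@]1(C)CC/C(CO)=C/C(=O)O | intermediate (not isolated)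
29 | butenolide bis-silyl ether | C[C@@H]1CC[C@@]2(O[Si](CC)(CC)CC)[C@@H](C[C@@H](O[Si](C)(C)C(C)(C)C)C2(C)C)C(=O)[C@@]1(C)CCC1=CC(=O)OC1 | intermediate
30 | CNP0077405.2 | C[C@@H]1CC[C@@]2(O)[C@@H](C[C@@H](O)C2(C)C)C(=O)[C@@]1(C)CCC1=CC(=O)OC1 | target

**Step count and risks**

Total steps: 21. Longest linear sequence: 20 (steps 1–14 and 16–21; step 15 is the side branch).

Steps most likely to fail:

Step 17. The congested shift (a quaternary and a tertiary centre are joined) may be outrun at 180 °C by migration of the exocyclic enol ether double bond into the ring or by ionisation of the allylic C10–O bond. Fallback: setting out from 22, treatment with Al(i-Bu)3 in CH2Cl2 at −78 °C → rt lets the Lewis acid bind the ether oxygen, so the rearrangement runs at low temperature through a more polarised transition state, and the aluminium-bound ketone is reduced in the flask by β-hydride transfer to the cyclohept-4-en-6-ol F1 (C6 epimers). Dess–Martin oxidation of F1 comes back to the route at 23.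

Step 19. The C5 enolate may expel triethylsilanolate from C1 (β-elimination), or the equilibrium may not lie on the side of the trans fusion. Fallback: setting out from 24, LiN(i-Pr)2 in THF at −78 °C gives the lithium enolate F2, which is protonated at −78 °C by 2,6-di-tert-butylphenol with the proton entering C5 anti to the bulky C1 silyloxy group. This kinetic protonation comes back to the route at 25 without holding the β-silyloxy ketone under equilibrating base.

Step 16. Oxidative addition to the electron-rich tetrasubstituted iodo enol ether may be slow, so that protodeiodination or hydrolysis of the enol ether in the aqueous base takes over. Fallback: setting out from 20, hydroboration–oxidation (9-BBN; NaOH, H2O2) gives 2-(furan-3-yl)ethan-1-ol F3, iodination (I2, PPh3, imidazole) gives 3-(2-iodoethyl)furan F4, and zinc insertion (Zn dust, LiCl, THF) gives [2-(furan-3-yl)ethyl]zinc iodide F5. Anhydrous, base-free Negishi coupling of F5 with 18 (Pd(OAc)2, SPhos, THF, rt) comes back to the route at 22.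

Further compounds
F1 | step 17 | cyclohept-4-en-6-ol corresponding to 23 (C6 carbinol, both epimers) | C[C@@H]1C=C[C@@]2(O[Si](CC)(CC)CC)[C@H](C[C@@H](O[Si](C)(C)C(C)(C)C)C2(C)C)C(O)[C@@]1(C)CCc1ccoc1
F2 | step 19 | lithium C5–C6 enolate of 24 | C[C@@H]1CC[C@@]2(O[Si](CC)(CC)CC)C(C[C@@H](O[Si](C)(C)C(C)(C)C)C2(C)C)=C(O[Li])[C@@]1(C)CCc1ccoc1
F3 | step 16 | 2-(furan-3-yl)ethan-1-ol | OCCc1ccoc1
F4 | step 16 | 3-(2-iodoethyl)furan | ICCc1ccoc1
F5 | step 16 | [2-(furan-3-yl)ethyl]zinc iodide | I[Zn]CCc1ccoc1
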